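The summer flask holds substrate in the first phase and reagent in a second phase, from which the reagent crosses into the reaction phase. It has been followed to 120 min and is asked about at 4.0 h. The dawn run holds twice the substrate.

| flask | substrate | reagent in the second phase | remark | time | volume of the second phase over the first |
|---|---|---|---|---|---|
| summer | 16 mM | 16 mM | the very flask that is asked about, followed so far |  |  |
| dawn | 32 mM | 16 mM | run made earlier |  |  |
| flask | 16 mM | 16.0 mM |  | 4.0 h | 0.50 |

summer run (percent of the substrate charged)

| time / min | target / % | substrate / % |
|---|---|---|
| 8.00 | 10.9 | 88.9 |
| 25.0 | 23.4 | 68.7 |
| 40.0 | 24.8 | 60.9 |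
| 60.0 | 22.3 | 58.0 |
| 90.0 | 16.5 | 57.2 |
| 120 | 13.3 | 57.5 |

dawn run (percent of the substrate charged)

| time / h | target / % | substrate / % |
|---|---|---|
| 0.250 | 14.7 | 81.6 |
| 0.333 | 18.0 | 77.8 |
| 0.667 | 19.7 | 72.0 |
| 1.00 | 18.0 | 71.2 |
| 1.50 | 14.0 | 72.6 |
| 3.00 | 8.5 | 75.4 |

(readings scatter by 0.5 percentage points)

- in the second phase: reagent in the second phase; everything else is in the first
- charges count per volume of the first phase; a concentration in a rate is the amount of a species over the volume of its own phase; every rate counts per litre of the first phase
- steps thought possible: reagent in the reaction phase + target -> over-reacted product; reagent in the reaction phase -> decomposed reagent; reagent in the reaction phase <-> reagent in the second phase; substrate + reagent in the reaction phase <-> target; reagent in the reaction phase -> decomposition product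
- the earlier runs hold the two phases in the same ratio of volumes as the flask asked about

- how much target there is at 4.0 h, in percent of the substrate charged
- the change that raises the amount of target at 4.0 h, in percent of the substrate charged most ("none" if none brings more than 2 percentage points) (green / teal / none)
- amount of target at 4.0 h, in percent of the substrate charged, after green

- green: doubling the amount of reagent in the second phase, all else as stated
- teal: doubling the transfer coefficient of the reagent in the second phase, all else as stated

Late in the summer flask, two readings seem not to go together: target falls from 16.5% to 13.3% of the charge, while substrate reads 57.2%, then 57.5%, a change smaller than target's. The reckoning therefore freezes substrate. If binding then holds its balance, reagent in the reaction phase stands in proportion to target. Over-reaction consumes reagent and target together, so the rate of that step goes as target's square; decomposition of the reagent adds a loss that goes as target itself, so a straight climb of the reciprocal of target's fraction, the second-order plot, is a working approximation for a short stretch of the tail. Call the reciprocal climb, the rise per hour of one over target's fraction of the charge, 3.03 h⁻¹, as read from the summer flask. The dawn tail reads 3.08 h⁻¹, whereas first-order rates read from the same tails differ, 0.517 h⁻¹ against 0.333 h⁻¹. Carried on from the last summer reading, the climb gives 7.36% at 4.0 h.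

The forecast gives 7.5%, names none as the best change and puts green at 3.5%, reasoning that “target slowly reverts, and the released reagent destroys more target”.

    reagent in the reaction phase + target → over-reacted product (k = 0.0556 M⁻¹ s⁻¹)
    reagent in the reaction phase → decomposed reagent (k = 1.02 × 10⁻⁴ s⁻¹)
    reagent in the reaction phase ⇌ reagent in the second phase, rate k3*([reagent in the reaction phase] - [reagent in the second phase]/K3) per volume of the first phase (partition coefficient = 0.570, kL = 6.61 × 10⁻⁴ s⁻¹)
    substrate + reagent in the reaction phase ⇌ target (K = 136 M⁻¹, k = 0.0494 M⁻¹ s⁻¹)
    reagent in the reaction phase → decomposition product (k = 1.43 × 10⁻⁷ s⁻¹)

The summer flask gives 6.88%, and green gives 4.67%; green changes target by −2.2 percentage points and teal by −0.17 points, so the answer is none. The climb reaches 6.76% for the dawn flask at 4.0 h, which holds 6.45%. In the summer flask at 4.0 h, binding relaxes with a half-life of 0.219 h, short against the time and against the 5.2 h that the forward step alone gives substrate. The summer flask then holds substrate at 60.6% of the charge beside over-reacted product at 32.5%.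

The readings stem from a simulated flask from invented constants.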